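Manuifolin D is cut at the two bonds that tie the pyran ring to ring A, C4–C4a and O1–C8a. Ring A then becomes a 1,2-dihaloarene, and the C4–C3–C2–O1 chain with ring B becomes a cyclic alkenylboronic hemiester (a 1,2-oxaborole) in which boron holds C4 and O1 cis. One palladium-catalysed operation joins C4 to C4a (at the iodide) and O1 to C8a (at the bromide), exploiting the ortho relation of C4a and C8a, and gives an isoflav-3-ene. Iridium-catalysed asymmetric hydrogenation then sets C3. The 5'-(1,1-dimethylallyl) group comes from Claisen rearrangement of the 4'-prenyl ether, followed by re-prenylation and desilylation.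

Key step: step 5

Remark: isoflavan numbering is used (O1, C2, C3, C4, C4a to C8a in the chroman; primed locants in ring B, the 3-aryl ring); TIPS = tri(propan-2-yl)silyl.
Assumption: 3-bromo-4-iodophenol (9) is taken as a catalogue compound; para-iodination of 3-bromophenol would supply it otherwise.

Step 1
Reactants: 1 3-(benzyloxy)phenol
Product: 2 [3-(benzyloxy)phenoxy]tri(propan-2-yl)silane
Conditions: TIPSCl, imidazole, DMF, rt
Reagents that add atoms: chlorotri(propan-2-yl)silane, CC(C)[Si](Cl)(C(C)C)C(C)C
Why: Imidazole-promoted O-silylation of a phenol gives a bulky aryl silyl ether that should survive the later base, heat and hydrogenation and can be removed by fluoride at the end.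

Step 2
Reactants: 2 [3-(benzyloxy)phenoxy]tri(propan-2-yl)silane
Product: 3 [5-(benzyloxy)-2-bromophenoxy]tri(propan-2-yl)silane
Conditions: NBS (1.0 equiv), MeCN, 0 °C to rt
Reagents that add atoms: N-bromosuccinimide, O=C1CCC(=O)N1Br
Why: Electrophilic aromatic bromination should occur para to the benzyloxy group, which is the stronger para director (the silyl ether oxygen donates less), while the site between the two oxygens is too hindered.

Step 3
Reactants: 3 [5-(benzyloxy)-2-bromophenoxy]tri(propan-2-yl)silane; 4 prop-2-yn-1-ol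
Product: 8 4-[4-(benzyloxy)-2-(triisopropylsilyloxy)phenyl]-1,2-oxaborol-2(5H)-ol, via aryl Grignard reagent 5 (not isolated), via chloromagnesium propynolate 6 (not isolated), via oxamagnesole chelate 7 (not isolated)
Conditions: (a) 3, Mg, LiCl, THF, 40 °C; (b) 4, iPrMgCl (1.0 equiv), THF, 0 °C, then 5, CuI (10 mol%), Et2O/THF, 40 °C; (c) B(OMe)3, −78 °C to rt, then aq. NH4Cl
Reagents that add atoms: trimethyl borate, COB(OC)OC; water, O
Why: Copper-catalysed anti-carbomagnesiation of the propargylic alkoxide (Duboudin-type) should place the aryl group on the internal carbon and magnesium on the terminal carbon cis to CH2O in a five-membered chelate, and borylation of that alkenyl–magnesium bond followed by hydrolysis closes the cyclic boronic hemiester with the alkene geometry locked.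

Step 4
Reactants: 9 3-bromo-4-iodophenol
Product: 10 (3-bromo-4-iodophenoxy)tri(propan-2-yl)silane
Conditions: TIPSCl, imidazole, DMF, rt
Reagents that add atoms: chlorotri(propan-2-yl)silane, CC(C)[Si](Cl)(C(C)C)C(C)C
Why: O-silylation of the phenol gives the ring A partner, in which iodine sits para and bromine meta to the silyloxy group.

Step 5
Reactants: 8 4-[4-(benzyloxy)-2-(triisopropylsilyloxy)phenyl]-1,2-oxaborol-2(5H)-ol; 10 (3-bromo-4-iodophenoxy)tri(propan-2-yl)silane
Product: 12 4'-(benzyloxy)-2',7-bis(triisopropylsilyloxy)isoflav-3-ene [3-aryl-2H-chromene], via bromo allylic alcohol 11 (not isolated)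
Conditions: Pd(OAc)2 (5 mol%), t-BuXPhos (10 mol%), K3PO4 (3 equiv), toluene/H2O 20:1, 60 °C then 100 °C
Reagents that add atoms: none
Why: Zerovalent palladium should insert first into the C–I bond of 10, the alkenyl group of the borate of 8 transmetalates with retention of geometry and reductive elimination forms C4–C4a, giving 11 after B–O hydrolysis; a second oxidative addition into the neighbouring C–Br bond, alkoxide binding and C–O reductive elimination then form O1–C8a. The closest known reactions are the Suzuki–Miyaura coupling of cyclic alkenylboronic hemiesters and the palladium-catalysed intramolecular etherification of primary alcohols tethered to 2-bromoarenes, run in tandem as in the domino C-arylation/O-arylation of 1,2-dihaloarenes to benzofurans. The pyran ring is closed by C–O reductive elimination from a seven-membered oxapalladacycle, overall a [3+3] union of the C4–C3–C2–O1 unit with the C4a–C8a edge of ring A. No stereocentre is formed; only the alkene geometry matters, and it is fixed by the oxaborole ring, which places CH2O cis to the incoming aryl group so that the alkoxide can reach C8a. The step needs site selectivity (carbon to C4a, oxygen to C8a), secured by the halogen pattern of 10 (the iodide para to the silyloxy group reacts at 60 °C, the bromide only in the ring closure), and C–O reductive elimination faster than β-hydride elimination, for which the bulky di-tert-butylbiarylphosphine is chosen.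

Step 6
Reactants: 12 4'-(benzyloxy)-2',7-bis(triisopropylsilyloxy)isoflav-3-ene
Product: 13 (3R)-4'-(benzyloxy)-2',7-bis(triisopropylsilyloxy)isoflavan
Conditions: [Ir(cod)(ThrePHOX)][B(C6H3(CF3)2)4] (2 mol%), H2 (50 bar), CH2Cl2, rt
Reagents that add atoms: none
Why: Iridium–phosphinite-oxazoline catalysed asymmetric hydrogenation of a trisubstituted 3-aryl-2H-chromene, the reaction type used for isoflavans of the equol family, should set C3 under catalyst control; the ligand enantiomer opposite to the one that leads to the (S)-equol series is taken so that C3 becomes R.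

Step 7
Reactants: 13 (3R)-4'-(benzyloxy)-2',7-bis(triisopropylsilyloxy)isoflavan
Product: 14 (3R)-2',7-bis(triisopropylsilyloxy)isoflavan-4'-ol
Conditions: H2 (1 atm), Pd/C (palladium on carbon, 10%), EtOAc/EtOH, rt
Reagents that add atoms: none
Why: Hydrogenolysis of the benzyl ether should free only the 4'-phenol, before any alkene is present, and leaves the aryl silyl ethers, the chroman and C3 untouched.

Step 8
Reactants: 14 (3R)-2',7-bis(triisopropylsilyloxy)isoflavan-4'-ol
Product: 15 (3R)-4'-(3-methylbut-2-enyloxy)-2',7-bis(triisopropylsilyloxy)isoflavan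
Conditions: prenyl bromide, K2CO3, acetone, reflux
Reagents that add atoms: 1-bromo-3-methylbut-2-ene, CC(C)=CCBr
Why: Williamson etherification (SN2 at the primary allylic bromide) of the only free phenol.

Step 9
Reactants: 15 (3R)-4'-(3-methylbut-2-enyloxy)-2',7-bis(triisopropylsilyloxy)isoflavan
Product: 17 (3R)-5'-(2-methylbut-3-en-2-yl)-2',7-bis(triisopropylsilyloxy)isoflavan-4'-ol, via ortho-dienone 16 (not isolated)
Conditions: PhNEt2, 190 °C, sealed tube
Reagents that add atoms: none
Why: Aromatic Claisen rearrangement ([3,3]-sigmatropic shift) should bond the dimethyl-substituted allyl terminus to C5', the ortho carbon not flanked by the bulky 2'-silyloxy group, and the dienone then tautomerises to the phenol; the para position is blocked by C3, the amine solvent suppresses acid-induced cyclisation, and C3 is remote.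

Step 10
Reactants: 17 (3R)-5'-(2-methylbut-3-en-2-yl)-2',7-bis(triisopropylsilyloxy)isoflavan-4'-ol
Product: 18 (3R)-5'-(2-methylbut-3-en-2-yl)-4'-(3-methylbut-2-enyloxy)-2',7-bis(triisopropylsilyloxy)isoflavan
Conditions: prenyl bromide, K2CO3, Bu4NI (cat.), acetone, reflux
Reagents that add atoms: 1-bromo-3-methylbut-2-ene, CC(C)=CCBr
Why: Williamson etherification of the hindered phenol, with iodide catalysis to compensate for the ortho tertiary alkyl group.

Step 11
Reactants: 18 (3R)-5'-(2-methylbut-3-en-2-yl)-4'-(3-methylbut-2-enyloxy)-2',7-bis(triisopropylsilyloxy)isoflavan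
Product: 19 manuifolin D, (3R)-5'-(2-methylbut-3-en-2-yl)-4'-(3-methylbut-2-enyloxy)isoflavan-2',7-diol
Conditions: TBAF, AcOH, THF, 0 °C to rt
Reagents that add atoms: none
Why: Fluoride-induced cleavage of both aryl Si–O bonds under acetic acid buffering should release the two phenols without touching the prenyl ether, the terminal alkene or C3.

Compound list
1 | 3-(benzyloxy)phenol | Oc1cccc(OCc2ccccc2)c1 | starting material
2 | [3-(benzyloxy)phenoxy]tri(propan-2-yl)silane | CC(C)[Si](Oc1cccc(OCc2ccccc2)c1)(C(C)C)C(C)C | intermediate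
3 | [5-(benzyloxy)-2-bromophenoxy]tri(propan-2-yl)silane | CC(C)[Si](Oc1cc(OCc2ccccc2)ccc1Br)(C(C)C)C(C)C | intermediate
4 | prop-2-yn-1-ol | C#CCO | starting material
5 | [4-(benzyloxy)-2-(triisopropylsilyloxy)phenyl]magnesium bromide (formed in the flask) | CC(C)[Si](Oc1cc(OCc2ccccc2)ccc1[Mg]Br)(C(C)C)C(C)C | intermediate
6 | chloromagnesium prop-2-yn-1-olate (formed in the flask) | C#CCO[Mg]Cl | intermediate
7 | 4-[4-(benzyloxy)-2-(triisopropylsilyloxy)phenyl]-2,5-dihydro-1,2-oxamagnesole (formed in the flask) | CC(C)[Si](Oc1cc(OCc2ccccc2)ccc1C1=C[Mg]OC1)(C(C)C)C(C)C | intermediate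
8 | 4-[4-(benzyloxy)-2-(triisopropylsilyloxy)phenyl]-1,2-oxaborol-2(5H)-ol | CC(C)[Si](Oc1cc(OCc2ccccc2)ccc1C1=CB(O)OC1)(C(C)C)C(C)C | intermediate
9 | 3-bromo-4-iodophenol | Oc1ccc(I)c(Br)c1 | starting material
10 | (3-bromo-4-iodophenoxy)tri(propan-2-yl)silane | CC(C)[Si](Oc1ccc(I)c(Br)c1)(C(C)C)C(C)C | intermediate
11 | (Z)-2-[4-(benzyloxy)-2-(triisopropylsilyloxy)phenyl]-3-[2-bromo-4-(triisopropylsilyloxy)phenyl]prop-2-en-1-ol (formed in the flask) | OC/C(c1ccc(OCc2ccccc2)cc1O[Si](C(C)C)(C(C)C)C(C)C)=C\c1ccc(O[Si](C(C)C)(C(C)C)C(C)C)cc1Br | intermediate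
12 | 4'-(benzyloxy)-2',7-bis(triisopropylsilyloxy)isoflav-3-ene | CC(C)[Si](Oc1ccc2C=C(COc2c1)c1ccc(OCc2ccccc2)cc1O[Si](C(C)C)(C(C)C)C(C)C)(C(C)C)C(C)C | intermediate
13 | (3R)-4'-(benzyloxy)-2',7-bis(triisopropylsilyloxy)isoflavan | C(c1ccccc1)Oc1ccc([C@@H]2COc3cc(O[Si](C(C)C)(C(C)C)C(C)C)ccc3C2)c(O[Si](C(C)C)(C(C)C)C(C)C)c1 | intermediate
14 | (3R)-2',7-bis(triisopropylsilyloxy)isoflavan-4'-ol | Oc1ccc([C@@H]2COc3cc(O[Si](C(C)C)(C(C)C)C(C)C)ccc3C2)c(O[Si](C(C)C)(C(C)C)C(C)C)c1 | intermediate
15 | (3R)-4'-(3-methylbut-2-enyloxy)-2',7-bis(triisopropylsilyloxy)isoflavan | CC(C)=CCOc1ccc([C@@H]2COc3cc(O[Si](C(C)C)(C(C)C)C(C)C)ccc3C2)c(O[Si](C(C)C)(C(C)C)C(C)C)c1 | intermediate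
16 | ortho-dienone tautomer of 17: 6-(2-methylbut-3-en-2-yl)cyclohexa-2,4-dien-1-one form of ring B, C5' sp3 in either configuration (formed in the flask) | C=CC(C)(C)C1C=C([C@@H]2COc3cc(O[Si](C(C)C)(C(C)C)C(C)C)ccc3C2)C(O[Si](C(C)C)(C(C)C)C(C)C)=CC1=O | intermediate
17 | (3R)-5'-(2-methylbut-3-en-2-yl)-2',7-bis(triisopropylsilyloxy)isoflavan-4'-ol | C=CC(C)(C)c1cc([C@@H]2COc3cc(O[Si](C(C)C)(C(C)C)C(C)C)ccc3C2)c(O[Si](C(C)C)(C(C)C)C(C)C)cc1O | intermediate
18 | (3R)-5'-(2-methylbut-3-en-2-yl)-4'-(3-methylbut-2-enyloxy)-2',7-bis(triisopropylsilyloxy)isoflavan | C=CC(C)(C)c1cc([C@@H]2COc3cc(O[Si](C(C)C)(C(C)C)C(C)C)ccc3C2)c(O[Si](C(C)C)(C(C)C)C(C)C)cc1OCC=C(C)C | intermediate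
19 | manuifolin D | C=CC(C)(C)c1cc([C@@H]2COc3cc(O)ccc3C2)c(O)cc1OCC=C(C)C | target

Total step count: 11.
Longest linear sequence: 10 steps (steps 1–3 and 5–11); the ring A partner needs 1 step (step 4).

Steps most likely to fail

Step 5. The ring-closing half may be diverted by β-hydride elimination from the palladium alkoxide, which would reduce the C–Br bond and give the enal instead of the ether. The fallback separates the two bond formations and closes the ring only after saturation. It sets out from 8 and 10 and returns at 13. Suzuki–Miyaura coupling of 8 with 10 under Pd(PPh3)4, Na2CO3, DME/H2O at 50 °C should stop at the allylic alcohol 11, which is now isolated. Iridium-catalysed asymmetric hydrogenation of this trisubstituted allylic alcohol with the catalyst of step 6 should give (2R)-2-[4-(benzyloxy)-2-(triisopropylsilyloxy)phenyl]-3-[2-bromo-4-(triisopropylsilyloxy)phenyl]propan-1-ol F1. Palladium-catalysed intramolecular etherification of F1 (Pd(OAc)2, 2-(di-tert-butylphosphino)-1,1'-binaphthyl, Cs2CO3, toluene, 70 °C), the established chroman synthesis from 3-(2-bromoaryl)propan-1-ols, should then give 13.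

Step 6. The ortho-silyloxy group of ring B twists the aryl group out of the alkene plane, so that face discrimination by the catalyst may be poor or the reduction slow. The fallback replaces asymmetric catalysis by resolution. It sets out from 12 and returns at 14. Hydrogenation over Pd/C (H2, EtOAc/EtOH, rt) should saturate the alkene and cleave the benzyl ether together to give racemic 2',7-bis(triisopropylsilyloxy)isoflavan-4'-ol F2. Its enantiomers are separated by preparative chromatography on a chiral stationary phase (amylose tris(3,5-dimethylphenylcarbamate), supercritical CO2/MeOH) to deliver 14.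

Step 9. At 190 °C the prenyl ether may fragment to the phenol and isoprene, or the new ortho-(1,1-dimethylallyl)phenol may isomerise or cyclise further. The fallback builds the C5'–C bond by cross-coupling. It sets out from 14, bypasses steps 8 and 9, and returns at 17. Ortho-iodination of the phenol (I2, morpholine, CH2Cl2, 0 °C) at C5', the ortho site not flanked by the silyloxy group, should give (3R)-5'-iodo-2',7-bis(triisopropylsilyloxy)isoflavan-4'-ol F3. Suzuki–Miyaura coupling of F3 with 3-methylbut-2-enylboronic acid pinacol ester, under ligand control for bond formation at the substituted (γ) allyl terminus (Pd(OAc)2, bulky dialkylbiarylphosphine, K3PO4, THF/H2O, 40 °C), should install the 1,1-dimethylallyl group and give 17.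

Further compounds
F1 | step 5 | (2R)-2-[4-(benzyloxy)-2-(triisopropylsilyloxy)phenyl]-3-[2-bromo-4-(triisopropylsilyloxy)phenyl]propan-1-ol | C(c1ccccc1)Oc1ccc([C@@H](Cc2ccc(O[Si](C(C)C)(C(C)C)C(C)C)cc2Br)CO)c(O[Si](C(C)C)(C(C)C)C(C)C)c1
F2 | step 6 | racemic 2',7-bis(triisopropylsilyloxy)isoflavan-4'-ol | Oc1ccc(C2COc3cc(O[Si](C(C)C)(C(C)C)C(C)C)ccc3C2)c(O[Si](C(C)C)(C(C)C)C(C)C)c1
F3 | step 9 | (3R)-5'-iodo-2',7-bis(triisopropylsilyloxy)isoflavan-4'-ol | Ic1cc([C@@H]2COc3cc(O[Si](C(C)C)(C(C)C)C(C)C)ccc3C2)c(O[Si](C(C)C)(C(C)C)C(C)C)cc1O
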